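The whole plan rests on cutting the C3–C3a bond. The feature used is that carbonyl carbon C3 of the furanone ring is the single carbon between C3a of the resorcinol ring and the fully substituted C2, so the cut gives an aryl anion and the acyl group of a C17 α-keto acid whose C2 ketone is hidden in a 1,3-dithiane. In one operation the aryllithium from bis-MOM-protected 4-bromoresorcinol acylates the Weinreb amide of 2-farnesyl-1,3-dithiane-2-carboxylic acid, joining all 23 skeletal carbons without forming a ring or stereocentre. Unmasking C2 and the phenols lets the O1–C2 hemiketal ring close by itself; the one labile stereocentre is fixed last by resolution.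

Key step: step 4

Naming: farnesyl stands for (2E,6E)-3,7,11-trimethyldodeca-2,6,10-trien-1-yl; C1′, C2′ and so on count along it from the carbon bound to C2. The target is the 2R enantiomer (priorities at C2: O1 > OH > C3 > C1′).

Assumption: the C2 hemiketal can reopen to an achiral open-chain dione, so the target is taken to hold its configuration only in neutral media at or below room temperature. Because the ring closes as soon as the ortho-phenol and the C2 ketone coexist, the configuration is set by separating the enantiomers after the closure.

Step 1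
Reactants: 1 4-bromoresorcinol
Product: 2 1-bromo-2,4-bis(methoxymethoxy)benzene
Conditions: MOMCl (2.5 equiv), i-Pr2NEt (3 equiv), CH2Cl2, 0 °C → rt
Reagents that add atoms: chloromethyl methyl ether (MOMCl), COCCl
Why: Double Williamson-type O-alkylation of the two phenols by the α-chloro ether (through the methoxymethyl oxocarbenium ion) should give the bis-acetal, which is inert to organolithiums and places a lithium-coordinating oxygen ortho to bromine.

Step 2
Reactants: 3 ethyl 1,3-dithiane-2-carboxylate; 4 (2E,6E)-farnesyl bromide
Product: 6 ethyl 2-[(2E,6E)-farnesyl]-1,3-dithiane-2-carboxylate, via sodium enolate 5 (not isolated)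
Conditions: NaH (1.1 equiv), DMF/toluene, 0 °C → rt
Reagents that add atoms: none
Why: Enolate C-alkylation (SN2): the soft, ester- and bis-sulfur-stabilised carbanion should attack the primary allylic carbon of 4 directly, without allylic transposition and without touching the E alkenes.

Step 3
Reactants: 6 ethyl 2-[(2E,6E)-farnesyl]-1,3-dithiane-2-carboxylate
Product: 7 N-methoxy-N-methyl-2-[(2E,6E)-farnesyl]-1,3-dithiane-2-carboxamide
Conditions: MeNH(OMe)·HCl (2 equiv), i-PrMgCl (4 equiv), THF, −20 °C → rt
Reagents that add atoms: N,O-dimethylhydroxylamine hydrochloride, CNOC.Cl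
Why: Weinreb amide formation by aminolysis of an ester with the chloromagnesium amide made in the flask (addition–elimination); 6 has no α-hydrogen, so enolisation cannot compete, and the magnesium-chelated product resists a second attack.

Step 4
Reactants: 2 1-bromo-2,4-bis(methoxymethoxy)benzene; 7 N-methoxy-N-methyl-2-[(2E,6E)-farnesyl]-1,3-dithiane-2-carboxamide
Product: 10 [2,4-bis(methoxymethoxy)phenyl]{2-[(2E,6E)-farnesyl]-1,3-dithian-2-yl}methanone, via aryllithium 8 (not isolated), via chelated lithium carbinolamine adduct 9 (not isolated)
Conditions: 2 (1.6 equiv), n-BuLi (1.5 equiv), THF, −78 °C; then 7 (1.0 equiv), −78 → −20 °C; sat. aq. NH4Cl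
Reagents that add atoms: none
Why: Bromine–lithium exchange converts 2 into aryllithium 8, whose ortho acetal oxygen coordinates lithium, and 8 adds to the amide carbonyl of 7 to give adduct 9, in which lithium sits in a five-membered chelate closed by the N-methoxy oxygen. This chelate survives until the aqueous quench, so ketone 10 is released only when no aryllithium remains, which rules out a second addition. The closest known reaction type is the Weinreb ketone synthesis with an aryllithium, used here to make a 2-acyl-1,3-dithiane. The step forms only the C3–C3a bond: it closes no ring and leaves no stereocentre, because the carbinol centre of 9 is lost on collapse and C2 stays a symmetric thioketal carbon. The selectivity needed is one addition at a hindered carbonyl beside three trisubstituted alkenes and two acetals; the chelate secures mono-addition, the quaternary C2 offers the basic aryllithium no α-proton, and the thioketal carries C2 as a masked ketone that is neither electrophilic nor enolisable, so the C2′–C3′ double bond has no carbonyl to migrate towards. Low temperature lets the exchange outrun attack on the acetals, and the modest excess of 8 offsets the shielding of the carbonyl by the dithiane ring.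

Step 5
Reactants: 10 [2,4-bis(methoxymethoxy)phenyl]{2-[(2E,6E)-farnesyl]-1,3-dithian-2-yl}methanone
Product: 11 (4E,8E)-1-[2,4-bis(methoxymethoxy)phenyl]-5,9,13-trimethyltetradeca-4,8,12-triene-1,2-dione
Conditions: Dess–Martin periodinane (2.5 equiv), MeCN/CH2Cl2/H2O (8:1:1), rt
Reagents that add atoms: water, O
Why: Oxidative dethioketalisation with a hypervalent iodine reagent: sulfur attacks the pentavalent iodine centre, water displaces the activated sulfur at C2 twice and the dithiane unit leaves as the cyclic disulfide, while the alkenes, the acetals and the aryl ketone should be inert to this oxidant near neutrality.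

Step 6
Reactants: 11 (4E,8E)-1-[2,4-bis(methoxymethoxy)phenyl]-5,9,13-trimethyltetradeca-4,8,12-triene-1,2-dione
Product: 13 racemic 2,6-dihydroxy-2-[(2E,6E)-farnesyl]-1-benzofuran-3(2H)-one, via open-chain dihydroxyphenyl dione 12 (not isolated)
Conditions: 2 M HCl in THF/H2O (4:1), rt → 40 °C
Reagents that add atoms: none
Why: Acid-catalysed acetal hydrolysis frees both phenols (alcohol-free medium, so C2 cannot be trapped as a mixed ketal), and the ortho-phenol then adds to the non-conjugated, more electrophilic C2 ketone in a 5-exo-trig hemiketalisation that forms O1–C2; no chiral element is present, so C2 forms as the racemate and its configuration is chosen in step 7.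

Step 7
Reactants: 13 racemic 2,6-dihydroxy-2-[(2E,6E)-farnesyl]-1-benzofuran-3(2H)-one
Product: 14 (2R)-2,6-dihydroxy-2-[(2E,6E)-farnesyl]-1-benzofuran-3(2H)-one
Conditions: preparative HPLC on silica-bound amylose tris(3,5-dimethylphenylcarbamate), n-hexane/i-PrOH, 15 °C; fractions evaporated cold
Reagents that add atoms: none
Why: Resolution by chromatography on a chiral stationary phase: the enantiomers form diastereomeric adsorption complexes with the helical polysaccharide carbamate and should elute apart, the fraction with the R configuration at C2 (to be assigned by comparing its circular dichroism with a computed spectrum) is kept, and the S enantiomer can be re-equilibrated through open dione 12 with a trace of base and resolved again.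

Compound list
1 | 4-bromoresorcinol (4-bromobenzene-1,3-diol) | Oc1ccc(Br)c(O)c1 | starting material
2 | 1-bromo-2,4-bis(methoxymethoxy)benzene | COCOc1ccc(Br)c(OCOC)c1 | intermediate
3 | ethyl 1,3-dithiane-2-carboxylate | CCOC(=O)C1SCCCS1 | starting material
4 | (2E,6E)-farnesyl bromide | CC(C)=CCC/C(C)=C/CC/C(C)=C/CBr | starting material
5 | sodium enolate of ethyl 1,3-dithiane-2-carboxylate | [Na+].CCOC(=O)[C-]1SCCCS1 | intermediate (not isolated)
6 | ethyl 2-[(2E,6E)-farnesyl]-1,3-dithiane-2-carboxylate | CC(C)=CCC/C(C)=C/CC/C(C)=C/CC1(SCCCS1)C(=O)OCC | intermediate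
7 | N-methoxy-N-methyl-2-[(2E,6E)-farnesyl]-1,3-dithiane-2-carboxamide | CC(C)=CCC/C(C)=C/CC/C(C)=C/CC1(SCCCS1)C(=O)N(C)OC | intermediate
8 | [2,4-bis(methoxymethoxy)phenyl]lithium | [Li]c1ccc(OCOC)cc1OCOC | intermediate (not isolated)
9 | lithium [2,4-bis(methoxymethoxy)phenyl]{2-[(2E,6E)-farnesyl]-1,3-dithian-2-yl}[methoxy(methyl)amino]methanolate (N-methoxy chelate, racemic at the carbinol carbon) | CC(C)=CCC/C(C)=C/CC/C(C)=C/CC1(SCCCS1)C(O[Li])(N(C)OC)c1ccc(OCOC)cc1OCOC | intermediate (not isolated)
10 | [2,4-bis(methoxymethoxy)phenyl]{2-[(2E,6E)-farnesyl]-1,3-dithian-2-yl}methanone | CC(C)=CCC/C(C)=C/CC/C(C)=C/CC1(SCCCS1)C(=O)c1ccc(OCOC)cc1OCOC | intermediate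
11 | (4E,8E)-1-[2,4-bis(methoxymethoxy)phenyl]-5,9,13-trimethyltetradeca-4,8,12-triene-1,2-dione | CC(C)=CCC/C(C)=C/CC/C(C)=C/CC(=O)C(=O)c1ccc(OCOC)cc1OCOC | intermediate
12 | (4E,8E)-1-(2,4-dihydroxyphenyl)-5,9,13-trimethyltetradeca-4,8,12-triene-1,2-dione | CC(C)=CCC/C(C)=C/CC/C(C)=C/CC(=O)C(=O)c1ccc(O)cc1O | intermediate (not isolated)
13 | racemic 2,6-dihydroxy-2-[(2E,6E)-farnesyl]-1-benzofuran-3(2H)-one | CC(C)=CCC/C(C)=C/CC/C(C)=C/CC1(O)Oc2cc(O)ccc2C1=O | intermediate
14 | (2R)-2,6-dihydroxy-2-[(2E,6E)-3,7,11-trimethyldodeca-2,6,10-trien-1-yl]-1-benzofuran-3(2H)-one (CNP0212006.1) | CC(C)=CCC/C(C)=C/CC/C(C)=C/C[C@@]1(O)Oc2cc(O)ccc2C1=O | target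

Total steps: 7. Longest linear sequence: 6 steps (steps 2 to 7, from 3 to 14).

Steps most likely to fail

Step 4. Addition to the shielded amide carbonyl may be slow, so that on warming the aryllithium is lost to proton transfer or butylation, or the amide loses its N-methoxy group by base-induced elimination. The fallback sets out from 7 and comes back at 10, and it forms the same C3–C3a bond at a less hindered, more electrophilic carbonyl. Amide 7 is reduced with LiAlH4 (THF, −40 °C) to 2-[(2E,6E)-farnesyl]-1,3-dithiane-2-carbaldehyde F1. Aryllithium 8, made from 2 as in step 4, is added at −78 °C to give the racemic carbinol [2,4-bis(methoxymethoxy)phenyl]{2-[(2E,6E)-farnesyl]-1,3-dithian-2-yl}methanol F2. This electron-rich benzylic alcohol is oxidised with MnO2 in CH2Cl2 to 10, a reagent that leaves the thioketal and the alkenes alone.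

Step 7. The enantiomers may interconvert through ring opening during elution or evaporation, so that the collected fraction loses its purity. The fallback sets out from 13 and comes back at 14, and it resolves a derivative that cannot ring-open.
- Both hydroxyl groups are silylated with TESOTf and 2,6-lutidine (CH2Cl2, −78 → 0 °C) to give racemic 2,6-bis(triethylsilyloxy)-2-[(2E,6E)-farnesyl]-1-benzofuran-3(2H)-one F3.
- This non-polar compound is separated on the same stationary phase in alcohol-free eluent, and (2S)-2,6-bis(triethylsilyloxy)-2-[(2E,6E)-farnesyl]-1-benzofuran-3(2H)-one F4 is kept. Its spatial arrangement is that of 14; the descriptor changes only because O–Si outranks O–aryl.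
- HF·pyridine buffered with pyridine (THF, 0 °C) cleaves the two Si–O bonds and leaves both C2–O bonds intact, giving 14.

Step 6. Before the ring closes, acid may enolise the open dione and move the C2′–C3′ double bond into conjugation, released formaldehyde may attack the electron-rich ring, or HCl may add to the alkenes. The fallback sets out from 10 and comes back at 13, and it reverses the order of unmasking so that acid never meets an enolisable dione.
- The acetals are cleaved first with HCl in MeOH/THF at rt, where the only carbonyl has no α-hydrogen, to give (2,4-dihydroxyphenyl){2-[(2E,6E)-farnesyl]-1,3-dithian-2-yl}methanone F5.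
- The thioketal is then hydrolysed by the thiophilic, non-oxidising pair HgCl2/CaCO3 in MeCN/H2O (rt → 50 °C), the classical way to unmask 2-acyl-1,3-dithianes. The C2 ketone of 12 appears next to the free ortho-phenol in a buffered medium and is trapped at once as 13. Periodinane oxidants are avoided here because free phenols are present.

Further compounds
F1 | step 4 | 2-[(2E,6E)-farnesyl]-1,3-dithiane-2-carbaldehyde | CC(C)=CCC/C(C)=C/CC/C(C)=C/CC1(SCCCS1)C=O
F2 | step 4 | racemic [2,4-bis(methoxymethoxy)phenyl]{2-[(2E,6E)-farnesyl]-1,3-dithian-2-yl}methanol | CC(C)=CCC/C(C)=C/CC/C(C)=C/CC1(SCCCS1)C(O)c1ccc(OCOC)cc1OCOC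
F3 | step 7 | racemic 2,6-bis(triethylsilyloxy)-2-[(2E,6E)-farnesyl]-1-benzofuran-3(2H)-one | CC(C)=CCC/C(C)=C/CC/C(C)=C/CC1(O[Si](CC)(CC)CC)Oc2cc(O[Si](CC)(CC)CC)ccc2C1=O
F4 | step 7 | (2S)-2,6-bis(triethylsilyloxy)-2-[(2E,6E)-farnesyl]-1-benzofuran-3(2H)-one | CC(C)=CCC/C(C)=C/CC/C(C)=C/C[C@@]1(O[Si](CC)(CC)CC)Oc2cc(O[Si](CC)(CC)CC)ccc2C1=O
F5 | step 6 | (2,4-dihydroxyphenyl){2-[(2E,6E)-farnesyl]-1,3-dithian-2-yl}methanone | CC(C)=CCC/C(C)=C/CC/C(C)=C/CC1(SCCCS1)C(=O)c1ccc(O)cc1O
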